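**Retrosynthetic overview**
1. The dihydrofuran is cut at C6–O and C7–C(naphthyl): a late anodic [3+2] annulation joins 6,7-dehydrohinokiol and a 2-naphthol, and sets C6 and C7 on the α-face.
2. 6,7-Dehydrohinokiol comes from (+)-hinokiol by DDQ dehydrogenation; rings A/B/C and C3, C5, C10 are bought.
3. The achiral naphthol comes from its methyl ether, made by Heck–isomerisation of a naphthyl triflate with 4-methylpent-1-en-3-ol.
4. The triflate comes from Friedel–Crafts isopropylation of a simpler naphthyl triflate, itself from 6-methoxy-2-methyl-1-tetralone by aromatisation.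
5. Ring order: naphthalene (aromatisation) → abietane A/B/C (bought) → dihydrofuran (last).

Assumption: (+)-hinokiol (abieta-8,11,13-triene-3β,12-diol) is bought from natural-product suppliers as the chiral starting material; it is a catalogue compound but not a cheap bulk chemical. 6-Methoxy-2-methyl-1-tetralone and 4-methylpent-1-en-3-ol are taken as catalogue chemicals.

**Step 1**
Reactants: 1 6-methoxy-2-methyl-3,4-dihydronaphthalen-1(2H)-one (racemic)
Product: 3 6-methoxy-2-methylnaphthalen-1-ol, via α-bromo ketone 2 (not isolated)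
Conditions: PhNMe3Br3 (1.05 equiv), THF, 0 °C → rt; then DBU (3 equiv), 60 °C, N2
Reagents that add atoms: none
Why: Ketone α-bromination at the tertiary C2, then E2 loss of HBr with DBU and enolisation, delivers the aromatic naphthol (bromination–dehydrobromination aromatisation); the C2 stereocentre of racemic 1 disappears.

**Step 2**
Reactants: 3 6-methoxy-2-methylnaphthalen-1-ol
Product: 4 6-methoxy-2-methylnaphthalen-1-yl trifluoromethanesulfonate
Conditions: Tf2O, pyridine, CH2Cl2, 0 °C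
Reagents that add atoms: trifluoromethanesulfonic anhydride, O=S(=O)(OS(=O)(=O)C(F)(F)F)C(F)(F)F
Why: O-Triflation turns the C1 oxygen into a cross-coupling handle and deactivates that ring for the next step.

**Step 3**
Reactants: 4 6-methoxy-2-methylnaphthalen-1-yl trifluoromethanesulfonate
Product: 5 6-methoxy-2-methyl-5-(propan-2-yl)naphthalen-1-yl trifluoromethanesulfonate
Conditions: 2-bromopropane (1.5 equiv), AlCl3 (0.3 equiv), CH2Cl2, −20 → 0 °C
Reagents that add atoms: 2-bromopropane, CC(C)Br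
Why: Friedel–Crafts alkylation at C5, the α-position ortho to the methoxy group and the only strongly activated site, since the triflate ring is deactivated and C7 is a less reactive β-position.

**Step 4**
Reactants: 5 6-methoxy-2-methyl-5-(propan-2-yl)naphthalen-1-yl trifluoromethanesulfonate; 6 4-methylpent-1-en-3-ol (racemic)
Product: 7 1-[6-methoxy-2-methyl-5-(propan-2-yl)naphthalen-1-yl]-4-methylpentan-3-one
Conditions: Pd(OAc)2 (5 mol %), P(o-tol)3 (10 mol %), LiCl, NaHCO3, DMF, 100 °C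
Reagents that add atoms: none
Why: Heck arylation of the allylic alcohol under chloride (neutral-pathway) conditions puts the aryl group on the terminal carbon, and β-hydride elimination towards the carbinol gives the enol and hence the β-aryl ketone directly (Heck–isomerisation); the carbinol stereocentre of racemic 6 is lost.

**Step 5**
Reactants: 7 1-[6-methoxy-2-methyl-5-(propan-2-yl)naphthalen-1-yl]-4-methylpentan-3-one
Product: 8 1-[6-hydroxy-2-methyl-5-(propan-2-yl)naphthalen-1-yl]-4-methylpentan-3-one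
Conditions: BBr3, CH2Cl2, −78 → 0 °C; then H2O
Reagents that add atoms: none
Why: BBr3 cleavage of the aryl methyl ether (Lewis-acid demethylation) frees the naphthol and leaves the dialkyl ketone intact at low temperature.

**Step 6**
Reactants: 9 (+)-hinokiol (abieta-8,11,13-triene-3β,12-diol; 5α-H, 10β-Me)
Product: 10 6,7-dehydrohinokiol (abieta-6,8,11,13-tetraene-3β,12-diol; 5α-H, 10β-Me)
Conditions: DDQ (1.05 equiv), 1,4-dioxane, rt
Reagents that add atoms: none
Why: DDQ dehydrogenation by hydride abstraction from C7 (para to the free phenol) and loss of H6 gives the conjugated 4-hydroxystyrene; the unactivated 3β-carbinol and the C3, C5, C10 stereocentres are untouched.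

**Step 7**
Reactants: 10 6,7-dehydrohinokiol; 8 1-[6-hydroxy-2-methyl-5-(propan-2-yl)naphthalen-1-yl]-4-methylpentan-3-one
Product: 12 target CNP0584944.1 (6α-O, 7α-C dihydronaphthofuran annulated onto hinokiol; 3β-OH, 5α-H, 6β-H, 7β-H, 10β-Me), via quinone methide ether 11 (not isolated)
Conditions: graphite(+)/Pt(−), undivided cell, +0.9 V vs Ag/AgCl (2.1 F/mol), nBu4NPF6, 2,6-lutidine, CH2Cl2/HFIP 4:1, 0 °C → rt; 8 (2 equiv), slow addition of 10
Reagents that add atoms: none
Why: Proposed new method: at the low potential only the 4-hydroxystyrene 10 is oxidised (ECE, −2e/−H+) to its vinylogous phenoxonium ion (β-cation of a p-quinone methide), the naphthol oxygen of 8 (C1 blocked by iPr, as in β–O–4 lignol coupling) adds to C6 from the α-face anti to the axial C4β/C10β methyls to give quinone methide ether 11, and HFIP-promoted intramolecular 1,6-addition (Friedel–Crafts) of naphthalene C3 to C7 can only close cis, so C6 (α-O) and C7 (α-C) are both set by the bought C5/C10 centres; the closest known reactions are the anodic and photocatalytic oxidative [3+2] annulations of phenols with styrenes (opposite, 2-aryl regiochemistry, because there the phenol and not the alkene is oxidised) and the anodic 1,2-difunctionalisation of 4-hydroxystyrenes.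

**Compound list**
1 | 6-methoxy-2-methyl-3,4-dihydronaphthalen-1(2H)-one (racemic) | COc1ccc2c(c1)CCC(C)C2=O | starting material
2 | 2-bromo-6-methoxy-2-methyl-3,4-dihydronaphthalen-1(2H)-one (racemic) | COc1ccc2c(c1)CCC(C)(Br)C2=O | intermediate
3 | 6-methoxy-2-methylnaphthalen-1-ol | COc1ccc2c(O)c(C)ccc2c1 | intermediate
4 | 6-methoxy-2-methylnaphthalen-1-yl trifluoromethanesulfonate | COc1ccc2c(OS(=O)(=O)C(F)(F)F)c(C)ccc2c1 | intermediate
5 | 6-methoxy-2-methyl-5-(propan-2-yl)naphthalen-1-yl trifluoromethanesulfonate | COc1ccc2c(OS(=O)(=O)C(F)(F)F)c(C)ccc2c1C(C)C | intermediate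
6 | 4-methylpent-1-en-3-ol (racemic) | C=CC(O)C(C)C | starting material
7 | 1-[6-methoxy-2-methyl-5-(propan-2-yl)naphthalen-1-yl]-4-methylpentan-3-one | COc1ccc2c(CCC(=O)C(C)C)c(C)ccc2c1C(C)C | intermediate
8 | 1-[6-hydroxy-2-methyl-5-(propan-2-yl)naphthalen-1-yl]-4-methylpentan-3-one | Oc1ccc2c(CCC(=O)C(C)C)c(C)ccc2c1C(C)C | intermediate
9 | (+)-hinokiol, abieta-8,11,13-triene-3β,12-diol (5α-H, 10β-Me) | CC(C)c1cc2c(cc1O)[C@@]1(C)CC[C@H](O)C(C)(C)[C@@H]1CC2 | starting material
10 | 6,7-dehydrohinokiol, abieta-6,8,11,13-tetraene-3β,12-diol (5α-H, 10β-Me) | CC(C)c1cc2c(cc1O)[C@@]1(C)CC[C@H](O)C(C)(C)[C@@H]1C=C2 | intermediate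
11 | 3β-hydroxy-6α-{[6-methyl-5-(4-methyl-3-oxopentyl)-1-(propan-2-yl)naphthalen-2-yl]oxy}abieta-7,9(11),13-trien-12-one (p-quinone methide; 5α-H, 6β-H, 10β-Me) | CC(C)C1=CC2=C[C@H](Oc5ccc6c(CCC(=O)C(C)C)c(C)ccc6c5C(C)C)[C@H]3C(C)(C)[C@@H](O)CC[C@]3(C)C2=CC1=O | intermediate
12 | target CNP0584944.1: hinokiol annulated at C6 (α-O) and C7 (α-C) with the naphthol O and its ortho carbon C3 to a cis-fused dihydronaphtho[2,3-b]furan (3β-OH, 12-OH, 5α-H, 6β-H, 7β-H, 10β-Me) | Cc1ccc2c(C(C)C)c3c(cc2c1CCC(=O)C(C)C)[C@H]1c2cc(C(C)C)c(O)cc2[C@@]2(C)CC[C@H](O)C(C)(C)[C@@H]2[C@H]1O3 | target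

**Totals**
Total step count: 7. Longest linear sequence: 6 steps (steps 1–5, then step 7).

**Three steps most likely to fail**

Step 7 (the proposed new anodic annulation). Risks are homodimerisation of 10, C- or ipso-attack by the naphthol instead of O-attack, and over-oxidation of 12 to the aromatic naphthofuran. The fallback uses known chemistry, sets out from 9 (with 8) and returns at 12. Compound 9 is bis-silylated (TBSOTf, 2,6-lutidine) to 3,12-bis-O-TBS-hinokiol F1 and oxidised at the benzylic position (CrO3·3,5-dimethylpyrazole) to the 7-ketone F2. Formylation (NaH, HCO2Et) gives the 6-hydroxymethylene ketone F3, and deformylative diazo transfer (TsN3, Et3N) gives the 6-diazo-7-ketone F4. Rh2(OAc)4-catalysed O–H insertion of naphthol 8, followed by DBU equilibration at C6, gives the equatorial 6α-aryloxy-7-ketone F5. NaBH4 reduces both ketones to the diol F6. BF3·OEt2 ionises the benzylic alcohol and naphthalene C3 closes the ring (intramolecular Friedel–Crafts, cis by necessity) to the silylated cyclised carbinol F7. Dess–Martin periodinane restores the side-chain ketone in the bis-silyl ether F8, and HF·pyridine removes both silyl groups to give 12.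

Step 6 (DDQ dehydrogenation). Risks are over-oxidation of the electron-rich styrene 10 and DDQ adducts. The fallback sets out from 9 and returns at 10. Acetylation (Ac2O, pyridine) gives hinokiol diacetate F9, and CrO3/AcOH benzylic oxidation gives 7-oxohinokiol diacetate F10. LiAlH4 reduces the ketone and both esters to abieta-8,11,13-triene-3β,7,12-triol F11. Acid-catalysed dehydration of the p-hydroxybenzylic alcohol (cat. TsOH, benzene) gives 10.

Step 4 (Heck–isomerisation on the hindered 2-methyl-1-naphthyl triflate). Risks are slow oxidative addition and insertion, and β-hydride elimination in the wrong direction. The fallback sets out from 5 and returns at 7. Sonogashira coupling (Pd(PPh3)2Cl2, CuI, Et3N) with 4-methylpent-1-yn-3-ol gives the propargylic alcohol F12. Hydrogenation (H2, Pd/C) gives the saturated carbinol F13, and Dess–Martin oxidation gives 7.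

**Further compounds**
F1 | step 7 | 3β,12-bis(tert-butyldimethylsilyloxy)abieta-8,11,13-triene | CC(C)c1cc2c(cc1O[Si](C)(C)C(C)(C)C)[C@@]1(C)CC[C@H](O[Si](C)(C)C(C)(C)C)C(C)(C)[C@@H]1CC2
F2 | step 7 | 3β,12-bis(tert-butyldimethylsilyloxy)abieta-8,11,13-trien-7-one | CC(C)c1cc2c(cc1O[Si](C)(C)C(C)(C)C)[C@@]1(C)CC[C@H](O[Si](C)(C)C(C)(C)C)C(C)(C)[C@@H]1CC2=O
F3 | step 7 | 6-(hydroxymethylene)-3β,12-bis(tert-butyldimethylsilyloxy)abieta-8,11,13-trien-7-one | CC(C)c1cc2c(cc1O[Si](C)(C)C(C)(C)C)[C@@]1(C)CC[C@H](O[Si](C)(C)C(C)(C)C)C(C)(C)[C@@H]1C(=CO)C2=O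
F4 | step 7 | 6-diazo-3β,12-bis(tert-butyldimethylsilyloxy)abieta-8,11,13-trien-7-one | CC(C)c1cc2c(cc1O[Si](C)(C)C(C)(C)C)[C@@]1(C)CC[C@H](O[Si](C)(C)C(C)(C)C)C(C)(C)[C@@H]1C(=[N+]=[N-])C2=O
F5 | step 7 | 6α-{[6-methyl-5-(4-methyl-3-oxopentyl)-1-(propan-2-yl)naphthalen-2-yl]oxy}-3β,12-bis(tert-butyldimethylsilyloxy)abieta-8,11,13-trien-7-one | CC(C)c1cc2c(cc1O[Si](C)(C)C(C)(C)C)[C@@]1(C)CC[C@H](O[Si](C)(C)C(C)(C)C)C(C)(C)[C@@H]1[C@@H](Oc3ccc4c(CCC(=O)C(C)C)c(C)ccc4c3C(C)C)C2=O
F6 | step 7 | 6α-{[5-(3-hydroxy-4-methylpentyl)-6-methyl-1-(propan-2-yl)naphthalen-2-yl]oxy}-3β,12-bis(tert-butyldimethylsilyloxy)abieta-8,11,13-trien-7-ol (carbinol epimers) | CC(C)c1cc2c(cc1O[Si](C)(C)C(C)(C)C)[C@@]1(C)CC[C@H](O[Si](C)(C)C(C)(C)C)C(C)(C)[C@@H]1[C@@H](Oc3ccc4c(CCC(O)C(C)C)c(C)ccc4c3C(C)C)C2O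
F7 | step 7 | 3,12-bis-O-TBS ether of 12 with the side-chain ketone reduced to the carbinol | Cc1ccc2c(C(C)C)c3c(cc2c1CCC(O)C(C)C)[C@H]1c2cc(C(C)C)c(O[Si](C)(C)C(C)(C)C)cc2[C@@]2(C)CC[C@H](O[Si](C)(C)C(C)(C)C)C(C)(C)[C@@H]2[C@H]1O3
F8 | step 7 | 3,12-bis-O-TBS ether of 12 | Cc1ccc2c(C(C)C)c3c(cc2c1CCC(=O)C(C)C)[C@H]1c2cc(C(C)C)c(O[Si](C)(C)C(C)(C)C)cc2[C@@]2(C)CC[C@H](O[Si](C)(C)C(C)(C)C)C(C)(C)[C@@H]2[C@H]1O3
F9 | step 6 | hinokiol 3,12-diacetate | CC(C)c1cc2c(cc1OC(C)=O)[C@@]1(C)CC[C@H](OC(C)=O)C(C)(C)[C@@H]1CC2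
F10 | step 6 | 7-oxohinokiol 3,12-diacetate | CC(C)c1cc2c(cc1OC(C)=O)[C@@]1(C)CC[C@H](OC(C)=O)C(C)(C)[C@@H]1CC2=O
F11 | step 6 | abieta-8,11,13-triene-3β,7,12-triol (C7 epimers) | CC(C)c1cc2c(cc1O)[C@@]1(C)CC[C@H](O)C(C)(C)[C@@H]1CC2O
F12 | step 4 | 1-[6-methoxy-2-methyl-5-(propan-2-yl)naphthalen-1-yl]-4-methylpent-1-yn-3-ol | COc1ccc2c(C#CC(O)C(C)C)c(C)ccc2c1C(C)C
F13 | step 4 | 1-[6-methoxy-2-methyl-5-(propan-2-yl)naphthalen-1-yl]-4-methylpentan-3-ol | COc1ccc2c(CCC(O)C(C)C)c(C)ccc2c1C(C)C
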